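**Retrosynthetic overview**
1. Praesorether F ⇒ methyl orsellinate + an aminomethylated diaryl ether (ring B–O–ring C); the last C–C bond is made by ortho-quinone-methide alkylation between the two hydroxyls of the orsellinate.
2. The diaryl ether ⇒ a depsidone (dibenzo[b,e][1,4]dioxepin-11-one) by methanolysis; the lactone is a temporary tether that ends up as the CO2Me of ring C and the free OH of ring B.
3. Key disconnection: the diaryl ether C–O bond of the depsidone ⇒ a depside, closed by intramolecular dehydrogenative phenol O–H / aryl C–H coupling.
4. Depside ⇒ haematommic acid (from methyl orsellinate by formylation and ester O-demethylation) + 2-(dimethylaminomethyl)orcinol (from atranol by reductive amination).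
5. Ring order: all three benzene rings are bought; the only ring formed is the seven-membered dioxepinone (step 5), which is opened again in the last step.

Assumption: the target has no stereocentre and no stable stereoaxis, so it is one achiral compound and no stereocontrol is needed; methyl orsellinate and atranol are taken as catalogue chemicals.

**Step 1**
Reactants: 1 methyl orsellinate (methyl 2,4-dihydroxy-6-methylbenzoate)
Product: 3 methyl haematommate (methyl 3-formyl-2,4-dihydroxy-6-methylbenzoate), via α-chloro ether 2 (not isolated)
Conditions: Cl2CHOMe (1.2 equiv), TiCl4 (2.5 equiv), CH2Cl2, 0 °C → rt; then 1 M HCl, 0 °C; crystallise away the minor 5-formyl isomer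
Reagents that add atoms: dichloromethyl methyl ether COC(Cl)Cl; water O
Why: Rieche formylation, in which titanium chelation of the phenolic oxygens and the bond fixation of the chelated 2-hydroxybenzoate direct the electrophile to C3 between the two hydroxyls, and hydrolysis of 2 releases the aldehyde (no stereocentre is formed in the product).

**Step 2**
Reactants: 3 methyl haematommate
Product: 4 haematommic acid (3-formyl-2,4-dihydroxy-6-methylbenzoic acid)
Conditions: LiI (5 equiv), EtOAc, reflux, dark; then 1 M HCl, 0 °C; use at once
Reagents that add atoms: none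
Why: SN2 O-demethylation of the ester by iodide (nucleophilic ester dealkylation) attacks the methyl group and so is indifferent to the shielded 2,6-disubstituted carbonyl, while the neutral conditions and cold acidification spare the aldehyde and avoid decarboxylation of the β-resorcylic acid.

**Step 3**
Reactants: 5 atranol (2,6-dihydroxy-4-methylbenzaldehyde)
Product: 7 2-[(dimethylamino)methyl]-5-methylbenzene-1,3-diol, via iminium zwitterion 6 (not isolated)
Conditions: Me2NH (2 M in THF, 1.5 equiv), NaBH(OAc)3 (1.5 equiv), AcOH (1 equiv), DCE, rt
Reagents that add atoms: dimethylamine CNC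
Why: Reductive amination, in which the salicylaldehyde condenses to iminium 6 that triacetoxyborohydride reduces selectively, fixing the future bridging carbon on the position flanked by the two hydroxyls of a symmetric ring.

**Step 4**
Reactants: 4 haematommic acid; 7 2-[(dimethylamino)methyl]-5-methylbenzene-1,3-diol (2.5 equiv)
Product: 9 2-[(dimethylamino)methyl]-3-hydroxy-5-methylphenyl 3-formyl-2,4-dihydroxy-6-methylbenzoate (depside), via O-acylisourea 8 (not isolated)
Conditions: DCC (1.1 equiv), CH2Cl2–THF, 0 °C → rt; excess 7 recovered
Reagents that add atoms: none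
Why: Carbodiimide esterification of the kind used for lichen depsides, in which 8 acylates one of the two equivalent amine-activated hydroxyls of 7 (excess suppresses the diester) while the aldehyde-chelated 4-OH of the acid competes poorly.

**Step 5**
Reactants: 9 depside
Product: 11 9-[(dimethylamino)methyl]-3,8-dihydroxy-1,6-dimethyl-11-oxo-11H-dibenzo[b,e][1,4]dioxepine-4-carbaldehyde (depsidone), via cyclohexadienone 10 (not isolated)
Conditions: PhI(OCOCF3)2 (1.05 equiv, slow addition), CF3CO2H (1.1 equiv), (CF3)2CHOH (5 mM), −20 → 0 °C; then aq. NaHCO3
Reagents that add atoms: none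
Why: Proposed new method: the only electron-rich phenol (ring B C3–OH) exchanges onto iodine(III) and ionises in HFIP to a phenoxenium ion whose para carbon C6 (ortho to the ester oxygen; C2 is blocked by the protonated aminomethyl group and C4 is out of reach) is captured through a seven-membered transition state by the 2-OH of the haematommyl ring, and dienone 10 then tautomerises irreversibly to the aromatic depsidone, so the ester tether decides both which oxygen (2-OH, not 4-OH) and which carbon couple; the closest known reaction types are PIDA/PIFA para-selective oxidative C–O functionalisation of phenols in fluorinated alcohols, the oxidative cyclisation of 2-hydroxybenzophenones to grisadienediones and the enzymatic depside-to-depsidone coupling, whereas a direct reagent-based dehydrogenative depside-to-depsidone closure is, to my knowledge, not described.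

**Step 6**
Reactants: 11 depsidone; 1 methyl orsellinate (6 equiv)
Product: 14 Praesorether F, via ring-opened Mannich base 12 (not isolated), via ortho-quinone methide 13 (not isolated)
Conditions: MeOH, Et3N (0.2 equiv), rt → 40 °C; evaporate; then 1 (6 equiv), i-Pr2NEt (2 equiv), 1,4-dioxane, 100 °C, Ar; excess 1 recovered
Reagents that add atoms: methanol CO
Why: Amine-catalysed methanolysis of the strained aryl lactone (the known depsidone-to-diphenyl-ether opening) gives 12, whose doubly ortho-hydroxylated Mannich base loses Me2NH on heating to ortho-quinone methide 13, which is trapped by Michael addition and rearomatisation at C3 of excess methyl orsellinate, the position between its hydroxyls where orsellinate esters take soft carbon electrophiles.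

**Compound list**
1 | methyl orsellinate (methyl 2,4-dihydroxy-6-methylbenzoate) | COC(=O)c1c(C)cc(O)cc1O | starting material
2 | methyl 3-[chloro(methoxy)methyl]-2,4-dihydroxy-6-methylbenzoate (racemic, titanium-bound) | COC(Cl)c1c(O)cc(C)c(C(=O)OC)c1O | intermediate
3 | methyl haematommate (methyl 3-formyl-2,4-dihydroxy-6-methylbenzoate) | COC(=O)c1c(C)cc(O)c(C=O)c1O | intermediate
4 | haematommic acid (3-formyl-2,4-dihydroxy-6-methylbenzoic acid) | OC(=O)c1c(C)cc(O)c(C=O)c1O | intermediate
5 | atranol (2,6-dihydroxy-4-methylbenzaldehyde) | Cc1cc(O)c(C=O)c(O)c1 | starting material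
6 | 2-[(dimethyliminio)methyl]-3-hydroxy-5-methylphenolate (iminium zwitterion) | C[N+](C)=Cc1c(O)cc(C)cc1[O-] | intermediate
7 | 2-[(dimethylamino)methyl]-5-methylbenzene-1,3-diol | CN(C)Cc1c(O)cc(C)cc1O | intermediate
8 | N,N'-dicyclohexyl-O-(3-formyl-2,4-dihydroxy-6-methylbenzoyl)isourea (C=N geometry not defined) | O=Cc1c(O)cc(C)c(C(=O)OC(NC2CCCCC2)=NC2CCCCC2)c1O | intermediate
9 | 2-[(dimethylamino)methyl]-3-hydroxy-5-methylphenyl 3-formyl-2,4-dihydroxy-6-methylbenzoate | CN(C)Cc1c(O)cc(C)cc1OC(=O)c1c(C)cc(O)c(C=O)c1O | intermediate
10 | 9-[(dimethylamino)methyl]-3-hydroxy-1,6-dimethyl-8,11-dioxo-5a,8-dihydro-11H-dibenzo[b,e][1,4]dioxepine-4-carbaldehyde (racemic at C5a) | O=C1C=C(C)C2Oc3c(C=O)c(O)cc(C)c3C(=O)OC2=C1CN(C)C | intermediate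
11 | 9-[(dimethylamino)methyl]-3,8-dihydroxy-1,6-dimethyl-11-oxo-11H-dibenzo[b,e][1,4]dioxepine-4-carbaldehyde | CN(C)Cc1c(O)cc(C)c2Oc3c(C=O)c(O)cc(C)c3C(=O)Oc12 | intermediate
12 | methyl 2-{3-[(dimethylamino)methyl]-2,4-dihydroxy-6-methylphenoxy}-3-formyl-4-hydroxy-6-methylbenzoate | COC(=O)c1c(C)cc(O)c(C=O)c1Oc1c(C)cc(O)c(CN(C)C)c1O | intermediate
13 | methyl 3-formyl-4-hydroxy-2-[(2-hydroxy-6-methyl-3-methylidene-4-oxocyclohexa-1,5-dien-1-yl)oxy]-6-methylbenzoate | C=C1C(=O)C=C(C)C(Oc2c(C=O)c(O)cc(C)c2C(=O)OC)=C1O | intermediate
14 | Praesorether F | COC(=O)c1c(C)cc(O)c(Cc2c(O)cc(C)c(Oc3c(C=O)c(O)cc(C)c3C(=O)OC)c2O)c1O | target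

**Step count and risks**
Total: 6 steps. Longest linear sequence: 5 steps (1 → 3 → 4 → 9 → 11 → 14, i.e. steps 1, 2, 4, 5 and 6); step 3 is a one-step branch.

The three steps most likely to fail are 5, 4 and 6.

Step 5 (the new oxidative C–O ring closure). The product is a para-aryloxyphenol and may be oxidised further, and trifluoroacetate or solvent may capture the phenoxenium ion before the weakly nucleophilic chelated 2-OH does. The fallback uses known halogenation and copper chemistry. It sets out from 9: NBS (1.0 equiv) with CF3CO2H in MeCN at −20 °C brominates para to the free hydroxyl to give 6-bromo-2-[(dimethylamino)methyl]-3-hydroxy-5-methylphenyl 3-formyl-2,4-dihydroxy-6-methylbenzoate F2. An intramolecular Ullmann diaryl ether synthesis (CuI, N,N-dimethylglycine, K3PO4, dioxane, 90 °C) then closes the seven-membered ring, and the route is rejoined at 11.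

Step 4 (esterification with an unprotected, decarboxylation-prone hydroxy acid). Self-acylation through the 4-OH of 4, N-acylurea formation or loss of CO2 could erode the yield. The fallback sets out from 4: acetone, (CF3CO)2O and CF3CO2H at rt give the acetonide 7-hydroxy-2,2,5-trimethyl-4-oxo-4H-1,3-benzodioxine-8-carbaldehyde F1, in which the carboxyl and the 2-OH are masked. The sodium phenoxide of 7 (NaH, THF, 0 °C → rt, 2.5 equiv of 7) then opens the dioxinone by acyl transfer with loss of acetone, and the route is rejoined at 9.

Step 6 (one-pot lactone opening and quinone-methide coupling). Quinone methide 13 may be captured by the electron-rich ring B of another molecule instead of by the ester-deactivated methyl orsellinate, giving oligomers. The fallback sets out from 12, isolated after the methanolysis: sodium p-toluenesulfinate (5 equiv) in AcOH at 80 °C exchanges the amine for a sulfone, the soft sulfinate outcompeting every carbon nucleophile, to give methyl 2-{2,4-dihydroxy-6-methyl-3-[(4-methylbenzenesulfonyl)methyl]phenoxy}-3-formyl-4-hydroxy-6-methylbenzoate F3. This bench-stable quinone-methide equivalent is then unmasked with Cs2CO3 in MeCN at 0 °C → rt in the presence of the pre-formed phenoxide of 1 (3 equiv), so that generation and capture occur at low temperature and low stationary concentration, and the route is rejoined at 14.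

**Further compounds**
F1 | step 4 | 7-hydroxy-2,2,5-trimethyl-4-oxo-4H-1,3-benzodioxine-8-carbaldehyde | CC1(C)OC(=O)c2c(C)cc(O)c(C=O)c2O1
F2 | step 5 | 6-bromo-2-[(dimethylamino)methyl]-3-hydroxy-5-methylphenyl 3-formyl-2,4-dihydroxy-6-methylbenzoate | CN(C)Cc1c(O)cc(C)c(Br)c1OC(=O)c1c(C)cc(O)c(C=O)c1O
F3 | step 6 | methyl 2-{2,4-dihydroxy-6-methyl-3-[(4-methylbenzenesulfonyl)methyl]phenoxy}-3-formyl-4-hydroxy-6-methylbenzoate | COC(=O)c1c(C)cc(O)c(C=O)c1Oc1c(C)cc(O)c(CS(=O)(=O)c2ccc(C)cc2)c1O
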